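**Plan**

- Retrosynthesis: the O7–CH2OMe acetal is cut first. The two bonds that flank the dicarbonyl, C6–C(=O) and C(=O)–C1', are then cut back to a C6 aryl iodide, an oxalic bis(N-methoxy-N-methylamide) and 4-prenyloxyphenylmagnesium bromide. The pyran C3=C4 alkene is cut next (ring-closing metathesis), then C4=CH2, O5–CH3, C6–I and O1–C2.
- Forward, ring A: 2,4,6-trihydroxybenzaldehyde is bought; O7 is masked as a MOM ether, O1 receives the 1,1-dimethylallyl group, iodine is placed at C6 next to the still free O5–H, O5 is methylated, and the formyl carbon becomes the vinyl carbon C4.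
- Forward, pyran and chain: the pyran ring is closed by metathesis; the benzil chain is joined last at C6 by iodine–lithium exchange and double acyl substitution on the oxamide, and the MOM group is then removed.
- Enabling feature: the cis C3=C4 double bond of the pyran ring lies between the quaternary C2 and the aryl carbon C4a, and C4 can be taken from a formyl carbon that sits on ring A between O1 and O5.
- Stereochemistry: the target has no stereocentre; the cis ring alkene is imposed by the six-membered ring.

Key step: step 7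

Remark: atom numbers are those of the 2H-chromene target (O1, C2–C8a). The iodine is set at C6 before ring closure because C6 and C8 of the closed chromene are each flanked by two oxygens, so ortho-lithiation could not be relied on to tell them apart. N,N'-Dimethoxy-N,N'-dimethyloxamide is assumed to be purchased.

**Route**

Step 1
Reactants: 1 2,4,6-trihydroxybenzaldehyde
Product: 2 2,6-dihydroxy-4-(methoxymethoxy)benzaldehyde
Conditions: MOMCl (1.0 equiv), i-Pr2NEt (1.1 equiv), THF, 0 °C
Reagents that add atoms: chloromethyl methyl ether, COCCl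
Why: The 4-hydroxyl, para to the formyl group and the only one not held in a hydrogen bond to it, is the most acidic and most nucleophilic phenol, so one equivalent of MOMCl under amine base should etherify it selectively (chemoselective phenol O-alkylation, acetal protection).

Step 2
Reactants: 2 2,6-dihydroxy-4-(methoxymethoxy)benzaldehyde; 3 3-chloro-3-methylbut-1-yne
Product: 4 2-hydroxy-4-(methoxymethoxy)-6-[(2-methylbut-3-yn-2-yl)oxy]benzaldehyde
Conditions: K2CO3, KI, CuI (5 mol %), acetone, 50 °C, argon
Reagents that add atoms: none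
Why: Copper-catalysed propargylic O-alkylation of a phenoxide is the standard entry to aryl 1,1-dimethylpropargyl ethers; the two ortho hydroxyls are equivalent, and after the first alkylation the remaining one is locked in a hydrogen bond to the aldehyde, which should stop the reaction at the monoether well below the temperature of a propargyl Claisen rearrangement.

Step 3
Reactants: 4 2-hydroxy-4-(methoxymethoxy)-6-[(2-methylbut-3-yn-2-yl)oxy]benzaldehyde
Product: 5 2-hydroxy-4-(methoxymethoxy)-6-[(2-methylbut-3-en-2-yl)oxy]benzaldehyde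
Conditions: H2 (1 atm), Pd/CaCO3 poisoned with Pb(OAc)2, quinoline, EtOAc, rt
Reagents that add atoms: none
Why: Semihydrogenation of a terminal alkyne over lead-poisoned palladium in the presence of quinoline should stop at the alkene and leave the aldehyde, the aryl ether and the MOM acetal untouched.

Step 4
Reactants: 5 2-hydroxy-4-(methoxymethoxy)-6-[(2-methylbut-3-en-2-yl)oxy]benzaldehyde
Product: 6 2-hydroxy-3-iodo-4-(methoxymethoxy)-6-[(2-methylbut-3-en-2-yl)oxy]benzaldehyde
Conditions: N-iodosuccinimide (1.05 equiv), DMF, 0 °C → rt, dark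
Reagents that add atoms: N-iodosuccinimide, O=C1CCC(=O)N1I
Why: Electrophilic aromatic iodination of 2-hydroxy-4,6-dialkoxy aryl carbonyl compounds takes place ortho to the chelated hydroxyl, and here the other free position is also screened by the bulky tertiary ether, so the halogen should land on the carbon that becomes C6 of the chromene.

Step 5
Reactants: 6 2-hydroxy-3-iodo-4-(methoxymethoxy)-6-[(2-methylbut-3-en-2-yl)oxy]benzaldehyde
Product: 7 3-iodo-2-methoxy-4-(methoxymethoxy)-6-[(2-methylbut-3-en-2-yl)oxy]benzaldehyde
Conditions: MeI, K2CO3, DMF, rt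
Reagents that add atoms: iodomethane, CI
Why: Williamson methylation of the last free phenol proceeds at room temperature in DMF, far below the temperature at which the tertiary allyl aryl ether would undergo Claisen rearrangement.

Step 6
Reactants: 7 3-iodo-2-methoxy-4-(methoxymethoxy)-6-[(2-methylbut-3-en-2-yl)oxy]benzaldehyde
Product: 8 2-ethenyl-4-iodo-3-methoxy-5-(methoxymethoxy)-1-[(2-methylbut-3-en-2-yl)oxy]benzene
Conditions: Ph3PCH3Br, KOt-Bu, THF, 0 °C → rt
Reagents that add atoms: methyltriphenylphosphonium bromide, C[P+](c1ccccc1)(c1ccccc1)c1ccccc1.[Br-]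
Why: Wittig methylenation with the unstabilised ylide converts even 2,6-disubstituted benzaldehydes into styrenes under basic, cold conditions that the aryl iodide, the MOM acetal and the tertiary allyl ether tolerate.

Step 7
Reactants: 8 2-ethenyl-4-iodo-3-methoxy-5-(methoxymethoxy)-1-[(2-methylbut-3-en-2-yl)oxy]benzene
Product: 9 6-iodo-5-methoxy-7-(methoxymethoxy)-2,2-dimethyl-2H-chromene
Conditions: RuCl2(=CHPh)(PCy3)(H2IMes) (second-generation Grubbs catalyst, 5 mol %), CH2Cl2 (5 mM), 40 °C
Reagents that add atoms: none
Why: The ruthenium benzylidene exchanges with one terminal olefin of 8 to give a tethered alkylidene, which undergoes intramolecular [2+2] cycloaddition with the second olefin and cycloreversion of the ruthenacyclobutane, releasing 9 and Ru=CH2, which carries the chain with loss of ethene. The closest known reaction type is the ring-closing metathesis of 2-vinylaryl allyl and 1,1-dimethylallyl ethers to 2H-chromenes. The pyran ring is closed as a six-membered ring by forming the C3=C4 double bond between the two former vinyl carbons, O1–C2 and C4–C4a being already in place, and the ring allows only the cis alkene. No stereocentre is formed. The step needs ring closure to outrun intermolecular metathesis and thermal Claisen rearrangement of the tertiary allyl aryl ether: the gem-dimethyl group at C2 (Thorpe–Ingold effect) and the ortho tether hold the olefins together, the quaternary C2 rules out olefin migration, high dilution and 40 °C are used, and the aryl iodide and MOM acetal are inert to the ruthenium carbene.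

Step 8
Reactants: 10 4-bromophenol; 11 prenyl bromide (1-bromo-3-methylbut-2-ene)
Product: 12 1-bromo-4-[(3-methylbut-2-en-1-yl)oxy]benzene
Conditions: K2CO3, acetone, reflux
Reagents that add atoms: none
Why: Williamson etherification of a phenoxide with a primary allylic bromide is fast and gives the O-prenyl ether under these mild conditions.

Step 9
Reactants: 9 6-iodo-5-methoxy-7-(methoxymethoxy)-2,2-dimethyl-2H-chromene; 13 N,N'-dimethoxy-N,N'-dimethyloxamide; 12 1-bromo-4-[(3-methylbut-2-en-1-yl)oxy]benzene
Product: 18 1-[5-methoxy-7-(methoxymethoxy)-2,2-dimethyl-2H-chromen-6-yl]-2-{4-[(3-methylbut-2-en-1-yl)oxy]phenyl}ethane-1,2-dione, via chromen-6-yllithium 14 (not isolated), via lithium hemiaminal alkoxide 15 (not isolated), via arylmagnesium bromide 16 (not isolated), via mixed bis-hemiaminal alkoxide 17 (not isolated)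
Conditions: 9, n-BuLi, THF, −78 °C; add to 13 (1.1 equiv), THF, −78 °C; then 16 (from 12, Mg, THF; 2.5 equiv), −78 °C → rt; aq. NH4Cl
Reagents that add atoms: none
Why: Iodine–lithium exchange fixes the carbanion at C6, and sequential addition of two different organometallic reagents to an oxalic bis(N-methoxy-N-methylamide) is a known route to unsymmetrical 1,2-diketones (double Weinreb acyl substitution), the first tetrahedral chelate masking one carbonyl while the second amide is attacked; the crowded aryllithium is added first so that the unhindered Grignard reagent, used in excess, performs the slower second addition.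

Step 10
Reactants: 18 1-[5-methoxy-7-(methoxymethoxy)-2,2-dimethyl-2H-chromen-6-yl]-2-{4-[(3-methylbut-2-en-1-yl)oxy]phenyl}ethane-1,2-dione
Product: 19 ficucaricone C, 1-(7-hydroxy-5-methoxy-2,2-dimethyl-2H-chromen-6-yl)-2-{4-[(3-methylbut-2-en-1-yl)oxy]phenyl}ethane-1,2-dione
Conditions: HCl (cat.), MeOH, 0 °C → rt
Reagents that add atoms: none
Why: Acid-catalysed acetal exchange with methanol cleaves a MOM ether ortho to an aryl ketone under conditions mild enough that the aryl prenyl ether and the 2,2-dimethylchromene should survive, and the freed O7–H is then held in a hydrogen bond to the C6 carbonyl.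

**Compound list**

1 | 2,4,6-trihydroxybenzaldehyde | O=Cc1c(O)cc(O)cc1O | starting material
2 | 2,6-dihydroxy-4-(methoxymethoxy)benzaldehyde | COCOc1cc(O)c(C=O)c(O)c1 | intermediate
3 | 3-chloro-3-methylbut-1-yne | C#CC(C)(C)Cl | starting material
4 | 2-hydroxy-4-(methoxymethoxy)-6-[(2-methylbut-3-yn-2-yl)oxy]benzaldehyde | COCOc1cc(O)c(C=O)c(OC(C)(C)C#C)c1 | intermediate
5 | 2-hydroxy-4-(methoxymethoxy)-6-[(2-methylbut-3-en-2-yl)oxy]benzaldehyde | COCOc1cc(O)c(C=O)c(OC(C)(C)C=C)c1 | intermediate
6 | 2-hydroxy-3-iodo-4-(methoxymethoxy)-6-[(2-methylbut-3-en-2-yl)oxy]benzaldehyde | COCOc1cc(OC(C)(C)C=C)c(C=O)c(O)c1I | intermediate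
7 | 3-iodo-2-methoxy-4-(methoxymethoxy)-6-[(2-methylbut-3-en-2-yl)oxy]benzaldehyde | COCOc1cc(OC(C)(C)C=C)c(C=O)c(OC)c1I | intermediate
8 | 2-ethenyl-4-iodo-3-methoxy-5-(methoxymethoxy)-1-[(2-methylbut-3-en-2-yl)oxy]benzene | COCOc1cc(OC(C)(C)C=C)c(C=C)c(OC)c1I | intermediate
9 | 6-iodo-5-methoxy-7-(methoxymethoxy)-2,2-dimethyl-2H-chromene | COCOc1cc2OC(C)(C)C=Cc2c(OC)c1I | intermediate
10 | 4-bromophenol | Oc1ccc(Br)cc1 | starting material
11 | prenyl bromide (1-bromo-3-methylbut-2-ene) | CC(C)=CCBr | starting material
12 | 1-bromo-4-[(3-methylbut-2-en-1-yl)oxy]benzene | CC(C)=CCOc1ccc(Br)cc1 | intermediate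
13 | N,N'-dimethoxy-N,N'-dimethyloxamide | CON(C)C(=O)C(=O)N(C)OC | starting material
14 | [5-methoxy-7-(methoxymethoxy)-2,2-dimethyl-2H-chromen-6-yl]lithium (formed in the flask) | [Li]c1c(OC)c2C=CC(C)(C)Oc2cc1OCOC | intermediate
15 | lithium 1-[5-methoxy-7-(methoxymethoxy)-2,2-dimethyl-2H-chromen-6-yl]-1,2-bis[methoxy(methyl)amino]-2-oxoethan-1-olate (formed in the flask) | CON(C)C(=O)C(O[Li])(N(C)OC)c1c(OC)c2C=CC(C)(C)Oc2cc1OCOC | intermediate
16 | {4-[(3-methylbut-2-en-1-yl)oxy]phenyl}magnesium bromide (formed in the flask) | CC(C)=CCOc1ccc([Mg]Br)cc1 | intermediate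
17 | mixed lithium and bromomagnesium bis-alkoxide of 1-[5-methoxy-7-(methoxymethoxy)-2,2-dimethyl-2H-chromen-6-yl]-1,2-bis[methoxy(methyl)amino]-2-{4-[(3-methylbut-2-en-1-yl)oxy]phenyl}ethane-1,2-diol (formed in the flask) | CON(C)C(O[Mg]Br)(c1ccc(OCC=C(C)C)cc1)C(O[Li])(N(C)OC)c1c(OC)c2C=CC(C)(C)Oc2cc1OCOC | intermediate
18 | 1-[5-methoxy-7-(methoxymethoxy)-2,2-dimethyl-2H-chromen-6-yl]-2-{4-[(3-methylbut-2-en-1-yl)oxy]phenyl}ethane-1,2-dione | COCOc1cc2OC(C)(C)C=Cc2c(OC)c1C(=O)C(=O)c1ccc(OCC=C(C)C)cc1 | intermediate
19 | ficucaricone C, 1-(7-hydroxy-5-methoxy-2,2-dimethyl-2H-chromen-6-yl)-2-{4-[(3-methylbut-2-en-1-yl)oxy]phenyl}ethane-1,2-dione | COc1c2c(cc(O)c1C(=O)C(=O)c1ccc(OCC=C(C)C)cc1)OC(C)(C)C=C2 | target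

**Count and risks**

Total: 10 steps. Longest linear sequence: 9 steps (steps 1–7, 9 and 10); step 8 is a one-step side branch.

Most likely to fail, in this order:

Step 9. The second addition may stall at the crowded tetrahedral adduct, or the adduct may break down early so that the excess Grignard reagent adds a second time at the freed ketone carbonyl. The fallback sets out from 9 (with 11 for the side chain), comes back at 18, and builds the dicarbonyl through the benzoin oxidation level:
- Purchased racemic methyl 4-hydroxymandelate would be O-prenylated with 11 (K2CO3, acetone) to methyl 2-hydroxy-2-{4-[(3-methylbut-2-en-1-yl)oxy]phenyl}acetate F1.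
- Silylation (TBSCl, imidazole, DMF) would give methyl 2-[(tert-butyldimethylsilyl)oxy]-2-{4-[(3-methylbut-2-en-1-yl)oxy]phenyl}acetate F2.
- Amidation (MeNH(OMe)·HCl, i-PrMgCl, THF, −20 °C) would give 2-[(tert-butyldimethylsilyl)oxy]-N-methoxy-N-methyl-2-{4-[(3-methylbut-2-en-1-yl)oxy]phenyl}acetamide F3.
- Aryllithium 14 (from 9, n-BuLi, THF, −78 °C) should add once to this Weinreb amide to give 2-[(tert-butyldimethylsilyl)oxy]-1-[5-methoxy-7-(methoxymethoxy)-2,2-dimethyl-2H-chromen-6-yl]-2-{4-[(3-methylbut-2-en-1-yl)oxy]phenyl}ethan-1-one F4.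
- Tetrabutylammonium fluoride in THF would free 2-hydroxy-1-[5-methoxy-7-(methoxymethoxy)-2,2-dimethyl-2H-chromen-6-yl]-2-{4-[(3-methylbut-2-en-1-yl)oxy]phenyl}ethan-1-one F5.
- Dess–Martin periodinane (NaHCO3, CH2Cl2) would oxidise this benzoin to 18. The carbinol centre is racemic throughout and vanishes in the oxidation.

Step 7. Initiation may be slow at both encumbered olefins (a 2,6-dioxygenated styrene and a vinyl group on a quaternary carbon), so that catalyst decay or intermolecular metathesis takes over. The fallback sets out from 7, comes back at 9, and closes the pyran by oxa-6π electrocyclisation of an ortho-quinone methide instead: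
- The tertiary allyl ether of 7 would be removed with zerovalent palladium (Pd(PPh3)4 cat., morpholine, THF, rt) to give 6-hydroxy-3-iodo-2-methoxy-4-(methoxymethoxy)benzaldehyde F6.
- 2-Methylprop-1-enylmagnesium bromide (2.5 equiv, THF, 0 °C) would add to the aldehyde to give racemic 2-(1-hydroxy-3-methylbut-2-en-1-yl)-4-iodo-3-methoxy-5-(methoxymethoxy)phenol F7.
- Warming this diol (toluene, 80 °C, with a trace of pyridinium p-toluenesulfonate if needed) should dehydrate it to the quinone methide, which closes to 9.

Step 2. Alkylation of the hydrogen-bonded phenoxide by the tertiary propargylic chloride may be slow, with elimination of the chloride to the enyne and some dialkylation. The fallback sets out from 2 and comes back at 5. A Tsuji–Trost O-allylation with purchased tert-butyl 2-methylbut-3-en-2-yl carbonate (Pd(PPh3)4 cat., THF, 0 °C) should deliver the branched 1,1-dimethylallyl ether 5 directly, through attack of the phenoxide at the more substituted terminus of the allylpalladium cation. Steps 2 and 3 are both replaced, and no compound outside the list is made (F0).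

**Further compounds**

F1 | step 9 | methyl 2-hydroxy-2-{4-[(3-methylbut-2-en-1-yl)oxy]phenyl}acetate (racemic) | COC(=O)C(O)c1ccc(OCC=C(C)C)cc1
F2 | step 9 | methyl 2-[(tert-butyldimethylsilyl)oxy]-2-{4-[(3-methylbut-2-en-1-yl)oxy]phenyl}acetate (racemic) | COC(=O)C(O[Si](C)(C)C(C)(C)C)c1ccc(OCC=C(C)C)cc1
F3 | step 9 | 2-[(tert-butyldimethylsilyl)oxy]-N-methoxy-N-methyl-2-{4-[(3-methylbut-2-en-1-yl)oxy]phenyl}acetamide (racemic) | CON(C)C(=O)C(O[Si](C)(C)C(C)(C)C)c1ccc(OCC=C(C)C)cc1
F4 | step 9 | 2-[(tert-butyldimethylsilyl)oxy]-1-[5-methoxy-7-(methoxymethoxy)-2,2-dimethyl-2H-chromen-6-yl]-2-{4-[(3-methylbut-2-en-1-yl)oxy]phenyl}ethan-1-one (racemic) | COCOc1cc2OC(C)(C)C=Cc2c(OC)c1C(=O)C(O[Si](C)(C)C(C)(C)C)c1ccc(OCC=C(C)C)cc1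
F5 | step 9 | 2-hydroxy-1-[5-methoxy-7-(methoxymethoxy)-2,2-dimethyl-2H-chromen-6-yl]-2-{4-[(3-methylbut-2-en-1-yl)oxy]phenyl}ethan-1-one (racemic) | COCOc1cc2OC(C)(C)C=Cc2c(OC)c1C(=O)C(O)c1ccc(OCC=C(C)C)cc1
F6 | step 7 | 6-hydroxy-3-iodo-2-methoxy-4-(methoxymethoxy)benzaldehyde | COCOc1cc(O)c(C=O)c(OC)c1I
F7 | step 7 | 2-(1-hydroxy-3-methylbut-2-en-1-yl)-4-iodo-3-methoxy-5-(methoxymethoxy)phenol (racemic) | COCOc1cc(O)c(C(O)C=C(C)C)c(OC)c1I
F0 | step 2 | none | none
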